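## Retrosynthetic overview

1. Target ⇐ double L-Selectride reduction of the 3,3′-dione ⇐ C11–C11′ bond by mixed Kolbe (decarboxylative) coupling of two C16 acids, unsaturated 14 and saturated 15.
2. 15 ⇐ 14 by HAT hydrogenation (8α-methyl), so both halves come from one intermediate.
3. 14 ⇐ Ireland–Claisen [3,3] rearrangement of allylic 7β-acetate 11; C7–O → C9–C11 chirality transfer sets C9 and the Δ7 olefin.
4. 11 ⇐ 1,3-transposition and inversion (epoxidation, Wharton, Mitsunobu) of bicyclic enone 7 ⇐ ring A closed by MHAT radical cyclization of an isopropenyl group onto an aldehyde.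
5. ⇐ (R)-carvone (ring B and C5 bought; C10 set by two α′-alkylations). Ring order: B (bought) → A (radical cyclization) → the two bicycles joined last.

Assumption: each decalin is numbered as in drimane (C1–C10, methyl on C8, chain carbon C11 on C9), primes mark the saturated half, α is the face opposite the C10 methyl, and reagents carry no compound numbers.

## Route

Step 1
Reactants: 1 (R)-(−)-carvone
Product: 3 (5R,6S)-6-methylcarvone, via lithium dienolate of carvone 2 (not isolated)
Conditions: LiN(i-Pr)2 (LDA), THF, −78 °C; then MeI, −78 → 0 °C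
Reagents that add atoms: iodomethane, CI
Why: Kinetic α′-deprotonation gives the cross-conjugated lithium dienolate, which is C-methylated (enolate alkylation) mainly anti to the neighbouring isopropenyl group; this centre is planarised again in step 2, so its ratio does not matter.

Step 2
Reactants: 3 (5R,6S)-6-methylcarvone
Product: 5 6-allyl-6-methylcarvone (allyl trans and methyl cis to isopropenyl), via lithium enolate of methylcarvone 4 (not isolated)
Conditions: LDA, THF/DMPU, −78 → −20 °C; then allyl bromide, → rt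
Reagents that add atoms: allyl bromide, C=CCBr
Why: A second α′-enolate alkylation builds the quaternary carbon (future C10): A1,2 strain turns the adjacent isopropenyl group pseudo-axial and allyl bromide enters anti to it, so the methyl ends cis and the allyl trans to isopropenyl, relayed from the bought C5 stereocentre.

Step 3
Reactants: 5 6-allyl-6-methylcarvone
Product: 6 3-[1,3-dimethyl-2-oxo-6-(prop-1-en-2-yl)cyclohex-3-en-1-yl]propanal (configuration as in 5)
Conditions: PdCl2(PhCN)2 (12 mol %), CuCl2·2H2O (12 mol %), AgNO2 (6 mol %), O2 (1 atm), t-BuOH/MeNO2 15:1, rt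
Reagents that add atoms: dioxygen, O=O
Why: Nitrite-modified, aldehyde-selective (anti-Markovnikov) Wacker oxidation converts only the monosubstituted alkene, the 1,1-disubstituted isopropenyl group and the enone being inert, and no stereocentre is touched.

Step 4
Reactants: 6 keto aldehyde
Product: 7 3β-hydroxy-11-nordrim-7-en-9-one
Conditions: Fe(acac)3 (30 mol %), PhSiH3, EtOH, 60 °C
Reagents that add atoms: none
Why: Hydrogen-atom transfer from the iron hydride to the isopropenyl group (Mukaiyama-type MHAT) gives the tertiary C4 radical, which adds 6-exo to the aldehyde carbon (reductive alkene–carbonyl radical cyclization) to close ring A with its gem-dimethyl group; the trans ring fusion is fixed by C5 and C10, and the new C3–OH is expected mainly equatorial (β), a centre that is re-set in steps 11 and 12.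

Step 5
Reactants: 7 3β-hydroxy-11-nordrim-7-en-9-one
Product: 8 7α,8α-epoxy-3β-hydroxy-11-nordriman-9-one
Conditions: 30 % H2O2, NaOH (0.3 equiv), MeOH, 0 °C
Reagents that add atoms: hydrogen peroxide, OO
Why: Weitz–Scheffer nucleophilic epoxidation: hydroperoxide adds to C7 axially from the α face, opposite the angular C10 methyl and trans to the C5–C4 bond as in carvone, and ring closure gives the 7α,8α-epoxide.

Step 6
Reactants: 8 7α,8α-epoxy-3β-hydroxy-11-nordriman-9-one
Product: 10 allylic diol 11-nordrim-8-ene-3β,7α-diol, via epoxy hydrazone 9 (not isolated)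
Conditions: N2H4·H2O (3 equiv), AcOH (cat.), MeOH, 0 °C → rt
Reagents that add atoms: none
Why: Wharton transposition: the epoxy hydrazone fragments through a vinyl diazene with loss of N2, placing the olefin at C8–C9 and leaving the untouched C7–O bond as the 7α allylic alcohol.

Step 7
Reactants: 10 11-nordrim-8-ene-3β,7α-diol
Product: 11 3β-hydroxy-11-nordrim-8-en-7β-yl acetate
Conditions: PPh3, DIAD, AcOH, THF, 0 °C → rt
Reagents that add atoms: acetic acid, CC(=O)O
Why: Mitsunobu esterification proceeds by SN2 inversion at the pseudo-axial allylic C7 to give the 7β-acetate needed for β-face delivery, while the neopentyl 3β-OH next to the gem-dimethyl carbon does not react.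

Step 8
Reactants: 11 3β-hydroxy-11-nordrim-8-en-7β-yl acetate
Product: 14 (3β-hydroxy-11-nordrim-7-en-9β-yl)acetic acid, via silyl ketene acetal 12 (not isolated), via bis-silyl ester 13 (not isolated)
Conditions: LDA (2.5 equiv), Me3SiCl (3 equiv), Et3N, THF, −78 °C → rt; PhMe, 100 °C; then 1 M HCl
Reagents that add atoms: none
Why: The Ireland–Claisen [3,3]-sigmatropic rearrangement of the silyl ketene acetal is suprafacial, so the C7β–O bond is traded for the C9β–C11 bond (cis to the C10 methyl) with simultaneous formation of the Δ7 trisubstituted olefin; the 3-OH is silylated in situ and freed on acidic work-up.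

Step 9
Reactants: 14 (3β-hydroxy-11-nordrim-7-en-9β-yl)acetic acid (about three quarters of the material)
Product: 15 (3β-hydroxy-11-nor-8βH-driman-9β-yl)acetic acid (8α-methyl)
Conditions: Mn(dpm)3 (10 mol %), PhSiH3, t-BuOOH, i-PrOH, rt
Reagents that add atoms: none
Why: Shenvi-type HAT hydrogenation reduces the trisubstituted olefin stepwise through the tertiary C8 radical and should give the thermodynamically preferred 8α-methyl (8β-H) isomer, diequatorial with the 9β side chain and free of the 1,3-diaxial clash with the C10 methyl that the 8β-methyl epimer from α-face catalytic hydrogenation would have.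

Step 10
Reactants: 14 (3β-hydroxy-11-nordrim-7-en-9β-yl)acetic acid (1 equiv); 15 (3β-hydroxy-11-nor-8βH-driman-9β-yl)acetic acid (3 equiv)
Product: 16 1-(3β-hydroxy-11-nordrim-7-en-9β-yl)-2-(3β-hydroxy-11-nor-8βH-driman-9β-yl)ethane
Conditions: undivided cell, Pt anode and Pt cathode, KOH (0.1 equiv), MeOH, ca. 0.2 A cm−2, 40 °C
Reagents that add atoms: none
Why: Mixed Kolbe electrolysis: anodic decarboxylation of both carboxylates gives primary C11 and C11′ radicals that dimerise to the C11–C11′ bond without touching any stereocentre; the excess of 15 steers 14 into the cross-product, which is separated from the two homodimers on AgNO3-impregnated silica.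

Step 11
Reactants: 16 3β,3′β-diol
Product: 17 1-(3-oxo-11-nordrim-7-en-9β-yl)-2-(3-oxo-11-nor-8βH-driman-9β-yl)ethane
Conditions: Dess–Martin periodinane, CH2Cl2, rt
Reagents that add atoms: none
Why: Dess–Martin oxidation converts both hindered secondary alcohols into ketones without affecting the trisubstituted olefin, erasing the C3 and C3′ configurations so that both can be set together.

Step 12
Reactants: 17 3,3′-dione
Product: 18 1-(3α-hydroxy-11-nordrim-7-en-9β-yl)-2-(3α-hydroxy-11-nor-8βH-driman-9β-yl)ethane (target)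
Conditions: LiBH(s-Bu)3 (L-Selectride), THF, −78 °C; then H2O
Reagents that add atoms: none
Why: The bulky hydride of L-Selectride attacks each 4,4-dimethyl-3-ketone from the equatorial side (the axial path is blocked by the axial hydrogens at C1 and C5), giving the axial 3α-alcohol in both halves under substrate control, which is the target.

## Compound list

1 | (R)-(−)-carvone, (5R)-2-methyl-5-(prop-1-en-2-yl)cyclohex-2-en-1-one | CC1=CC[C@@H](C(C)=C)CC1=O | starting material
2 | lithium cross-conjugated dienolate of carvone (C1–OLi, C1=C6) | CC1=CC[C@@H](C(C)=C)C=C1[O-].[Li+] | intermediate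
3 | (5R,6S)-6-methylcarvone (methyl trans to isopropenyl, major epimer) | CC1=CC[C@@H](C(C)=C)[C@H](C)C1=O | intermediate
4 | lithium enolate of 6-methylcarvone | CC1=CC[C@@H](C(C)=C)C(C)=C1[O-].[Li+] | intermediate
5 | 6-allyl-6-methylcarvone, allyl trans and methyl cis to the isopropenyl group | CC1=CC[C@@H](C(C)=C)[C@](C)(CC=C)C1=O | intermediate
6 | 3-[1,3-dimethyl-2-oxo-6-(prop-1-en-2-yl)cyclohex-3-en-1-yl]propanal, configuration as in 5 | CC1=CC[C@@H](C(C)=C)[C@](C)(CCC=O)C1=O | intermediate
7 | 3β-hydroxy-11-nordrim-7-en-9-one (trans-fused, 5α-H, 10β-methyl) | CC1=CC[C@H]2C(C)(C)[C@@H](O)CC[C@]2(C)C1=O | intermediate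
8 | 7α,8α-epoxy-3β-hydroxy-11-nordriman-9-one | C[C@@]12O[C@@H]1C[C@H]3C(C)(C)[C@@H](O)CC[C@]3(C)C2=O | intermediate
9 | hydrazone of epoxy ketone 8 | C[C@@]12O[C@@H]1C[C@H]3C(C)(C)[C@@H](O)CC[C@]3(C)C2=NN | intermediate
10 | 11-nordrim-8-ene-3β,7α-diol | CC1=C[C@@]2(C)CC[C@H](O)C(C)(C)[C@@H]2C[C@H]1O | intermediate
11 | 3β-hydroxy-11-nordrim-8-en-7β-yl acetate | CC1=C[C@@]2(C)CC[C@H](O)C(C)(C)[C@@H]2C[C@@H]1OC(C)=O | intermediate
12 | 3β-trimethylsilyloxy-11-nordrim-8-en-7β-yl 1-(trimethylsilyloxy)vinyl ether (silyl ketene acetal) | CC1=C[C@@]2(C)CC[C@H](O[Si](C)(C)C)C(C)(C)[C@@H]2C[C@@H]1OC(=C)O[Si](C)(C)C | intermediate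
13 | trimethylsilyl (3β-trimethylsilyloxy-11-nordrim-7-en-9β-yl)acetate | CC1=CC[C@H]2C(C)(C)[C@@H](O[Si](C)(C)C)CC[C@]2(C)[C@H]1CC(=O)O[Si](C)(C)C | intermediate
14 | (3β-hydroxy-11-nordrim-7-en-9β-yl)acetic acid | CC1=CC[C@H]2C(C)(C)[C@@H](O)CC[C@]2(C)[C@H]1CC(=O)O | intermediate
15 | (3β-hydroxy-11-nor-8βH-driman-9β-yl)acetic acid (8α-methyl) | OC(=O)C[C@H]1[C@H](C)CC[C@H]2C(C)(C)[C@@H](O)CC[C@]12C | intermediate
16 | 1-(3β-hydroxy-11-nordrim-7-en-9β-yl)-2-(3β-hydroxy-11-nor-8βH-driman-9β-yl)ethane | CC1=CC[C@H]2C(C)(C)[C@@H](O)CC[C@]2(C)[C@H]1CC[C@H]1[C@H](C)CC[C@H]2C(C)(C)[C@@H](O)CC[C@]12C | intermediate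
17 | 1-(3-oxo-11-nordrim-7-en-9β-yl)-2-(3-oxo-11-nor-8βH-driman-9β-yl)ethane | CC1=CC[C@H]2C(C)(C)C(=O)CC[C@]2(C)[C@H]1CC[C@H]1[C@H](C)CC[C@H]2C(C)(C)C(=O)CC[C@]12C | intermediate
18 | 1-(3α-hydroxy-11-nordrim-7-en-9β-yl)-2-(3α-hydroxy-11-nor-8βH-driman-9β-yl)ethane, CNP0194061.3 (onocer-7-ene-3,21-diol with both hydroxyls axial) | CC1=CC[C@H]2C(C)(C)[C@H](O)CC[C@]2(C)[C@H]1CC[C@H]1[C@H](C)CC[C@H]2C(C)(C)[C@H](O)CC[C@]12C | target

## Step count and risks

Total step count: 12. Longest linear sequence: 12 steps (1 → 14 → 15 → 16 → 18; acid 14 is used twice, once directly and once after step 9).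

Steps most likely to fail:

Step 4 (MHAT alkene–aldehyde cyclization). Radical addition to C=O is reversible, the precedent is mainly for ketones, and plain reduction of the isopropenyl group can compete. The fallback sets out from 3 and comes back at 7. The lithium enolate of 3 is added to acrylonitrile (LDA, THF, −78 °C) to give 6-(2-cyanoethyl)-6-methylcarvone F1. HAT-initiated radical cyclization of the isopropenyl group onto the nitrile (Fe(acac)3, PhSiH3, EtOH; acidic work-up of the imine) gives 11-nordrim-7-ene-3,9-dione F2. NaBH4 in MeOH at −40 °C then reduces the saturated C3 ketone by axial attack, in preference to the hindered conjugated C9 ketone, to give 7.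

Step 9 (HAT hydrogenation). If kinetic α-face hydrogen delivery to the C8 radical competes, the 8β-methyl epimer forms. The fallback sets out from 14 and comes back at 15. Esterification with Me3SiCHN2 gives methyl (3β-hydroxy-11-nordrim-7-en-9β-yl)acetate F3. Carbonyl-directed hydrogenation with [Ir(cod)(PCy3)(py)]PF6 and H2 in CH2Cl2 lets the 9β ester arm deliver hydrogen to the β face, giving methyl (3β-hydroxy-11-nor-8βH-driman-9β-yl)acetate F4. LiOH in THF/H2O then gives 15.

Step 10 (mixed Kolbe electrolysis). The coupling is statistical, and anodic over-oxidation or poor conductivity of these lipophilic acids could lower the yield. The fallback sets out from 14 and 15 and comes back at 16. Each acid is converted with N-hydroxyphthalimide, DIC and DMAP into its redox-active ester: N-phthalimidoyl (3β-hydroxy-11-nordrim-7-en-9β-yl)acetate F5 and N-phthalimidoyl (3β-hydroxy-11-nor-8βH-driman-9β-yl)acetate F6. The two esters (F6 in excess) are joined by nickel-electrocatalytic reductive doubly decarboxylative C(sp3)–C(sp3) cross-coupling (NiCl2·6H2O, terpyridine ligand, Mg anode, carbon cathode, NMP) to give 16.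

Further compounds
F1 | step 4 | 6-(2-cyanoethyl)-6-methylcarvone (cyanoethyl trans to isopropenyl) | CC1=CC[C@@H](C(C)=C)[C@](C)(CCC#N)C1=O
F2 | step 4 | 11-nordrim-7-ene-3,9-dione | CC1=CC[C@H]2C(C)(C)C(=O)CC[C@]2(C)C1=O
F3 | step 9 | methyl (3β-hydroxy-11-nordrim-7-en-9β-yl)acetate | CC1=CC[C@H]2C(C)(C)[C@@H](O)CC[C@]2(C)[C@H]1CC(=O)OC
F4 | step 9 | methyl (3β-hydroxy-11-nor-8βH-driman-9β-yl)acetate | COC(=O)C[C@H]1[C@H](C)CC[C@H]2C(C)(C)[C@@H](O)CC[C@]12C
F5 | step 10 | N-phthalimidoyl (3β-hydroxy-11-nordrim-7-en-9β-yl)acetate | CC1=CC[C@H]2C(C)(C)[C@@H](O)CC[C@]2(C)[C@H]1CC(=O)ON1C(=O)c2ccccc2C1=O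
F6 | step 10 | N-phthalimidoyl (3β-hydroxy-11-nor-8βH-driman-9β-yl)acetate | O=C(C[C@H]1[C@H](C)CC[C@H]2C(C)(C)[C@@H](O)CC[C@]12C)ON1C(=O)c2ccccc2C1=O
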